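**Retrosynthetic overview**

1. The target comes from a Diels–Alder adduct by saturating C5=C6 and oxidising a side-chain CH2OH to CO2H; the C2 methyl stereocentre is bought with the (S)-Roche ester.
2. Key step: an ester-tethered intramolecular Diels–Alder reaction of an acrylate onto a (Z,E)-diene carried by the quaternary carbon C13. It closes the δ-lactone and the cyclohexane together and sets C4, C7 and C8 at once, replacing the usual lactonisation plus intermolecular fragment coupling.
3. The diene comes from Sonogashira coupling and semi-hydrogenation of a C13 ethynyl group. C13 is made quaternary by electrophilic alkynylation of a cis-fused β-keto γ-lactone that ties C12 to C18; the same lactone is later reduced and its C18 oxygen closes the ether bridge by oxa-Michael addition.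
4. The keto lactone comes from a Cu(OTf)2/phosphoramidite-catalysed enantioselective desymmetrising conjugate addition of an (alkoxycarbonyloxy)methylzinc reagent (with a non-transferable Me3SiCH2 group on zinc) to 4,4-dimethylcyclohexa-2,5-dienone, then intramolecular Claisen acylation by the carbonate.
5. Ring order: carbocycle of ring A (bought) → temporary γ-lactone → tetrahydrofuran bridge → δ-lactone and cyclohexane together.

Assumption: atom labels C1–C20 follow the target SMILES from left to right (C1 methyl, C2, C3 carboxyl, C4–C9 cyclohexane, C10 lactone carbonyl, O11, C12, C13 spiro carbon, C14 ketone, C15, C16, O17, C18, C19, C20 gem-dimethyl carbon); the target is 2R,4R,7R,8S,13S,16R,19R.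
Assumption: the sense of induction of the phosphoramidite in step 4 cannot be predicted with certainty for this zinc reagent; the ligand antipode that delivers (S)-7 is used.

**Route**

Step 1
Reactants: 1 4,4-dimethylcyclohex-2-en-1-one
Product: 2 4,4-dimethylcyclohexa-2,5-dien-1-one
Conditions: IBX (1.5 equiv), DMSO, 80 °C
Reagents that add atoms: none
Why: IBX dehydrogenation of a ketone through its enol can only place the new double bond at the C5–C6 position and gives the symmetric cross-conjugated dienone; no stereocentre is formed.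

Step 2
Reactants: 3 chloromethyl propan-2-yl carbonate
Product: 4 iodomethyl propan-2-yl carbonate
Conditions: NaI (1.5 equiv), acetone, 40 °C, dark
Reagents that add atoms: sodium iodide [Na+].[I-]
Why: Finkelstein halide exchange at an activated α-oxygenated primary chloride, driven by precipitation of NaCl.

Step 3
Reactants: 4 iodomethyl propan-2-yl carbonate
Product: 6 {[(propan-2-yloxy)carbonyloxy]methyl}[(trimethylsilyl)methyl]zinc, via organozinc iodide 5 (not isolated)
Conditions: Zn dust (2 equiv, activated with BrCH2CH2Br and Me3SiCl), THF, 10 °C; decanted from excess Zn; Me3SiCH2Li (1.0 equiv, pentane), −78 °C → −30 °C; solvent exchanged to toluene, LiI filtered off, solution titrated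
Reagents that add atoms: zinc [Zn]; (trimethylsilyl)methyllithium [Li]C[Si](C)(C)C
Why: Oxidative insertion of zinc into the activated α-acyloxy C–I bond (the way the known (pivaloyloxy)methylzinc iodide is made) and then lithium-to-zinc transmetalation give a mixed diorganozinc whose Me3SiCH2 group is a non-transferable ligand, the carbonate surviving because exchange at the zinc iodide at −78 °C is far faster than carbonyl addition.

Step 4
Reactants: 2 4,4-dimethylcyclohexa-2,5-dien-1-one; 6 {[(propan-2-yloxy)carbonyloxy]methyl}[(trimethylsilyl)methyl]zinc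
Product: 7 [(1S)-2,2-dimethyl-5-oxocyclohex-3-en-1-yl]methyl propan-2-yl carbonate
Conditions: Cu(OTf)2 (3 mol%), (R,S,S)-phosphoramidite from (R)-BINOL and bis[(S)-1-phenylethyl]amine (6 mol%), 6 (1.3 equiv), toluene, −30 °C; 1 M HCl
Reagents that add atoms: none
Why: Proposed new method: copper/phosphoramidite-catalysed enantioselective conjugate addition of dialkylzincs to 4,4-disubstituted cyclohexa-2,5-dienones is the closest known reaction and distinguishes the two enantiotopic enone units, mixed diorganozincs with a Me3SiCH2 group are known to transfer only the other group and copper–zinc acyloxymethyl reagents are known to add to enones, so transmetalation of the carbonate-bearing CH2 group to the chiral copper complex, π-complexation of one enone and reductive elimination should deliver it to C19 and set 19S, while the zinc enolate formed is too electron-rich for a second addition.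

Step 5
Reactants: 7 [(1S)-2,2-dimethyl-5-oxocyclohex-3-en-1-yl]methyl propan-2-yl carbonate
Product: 8 (3aS,7aR)-4,4-dimethyl-3,3a,4,7a-tetrahydro-2-benzofuran-1,7-dione
Conditions: LiN(SiMe3)2 (2.2 equiv), THF, −78 °C → 0 °C; 1 M HCl
Reagents that add atoms: none
Why: Intramolecular Claisen (Dieckmann-type) acylation in which the only possible enolate (C13) attacks the tethered carbonate carbonyl 5-exo-trig and expels isopropoxide, the second equivalent of base storing the β-keto lactone as its enolate; the labile C13–H centre settles as the cis-fused lactone on work-up.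

Step 6
Reactants: 8 (3aS,7aR)-4,4-dimethyl-3,3a,4,7a-tetrahydro-2-benzofuran-1,7-dione
Product: 9 (3aR,7aS)-7a-ethynyl-4,4-dimethyl-3,3a,4,7a-tetrahydro-2-benzofuran-1,7-dione
Conditions: TMS-EBX (1.3 equiv), Bu4NF (1.3 equiv), THF, −78 °C → rt
Reagents that add atoms: 1-[(trimethylsilyl)ethynyl]-1,2-benziodoxol-3(1H)-one (TMS-EBX) C[Si](C)(C)C#CI1OC(=O)c2ccccc12
Why: Electrophilic α-alkynylation of a β-keto ester enolate by a hypervalent-iodine alkyne-transfer reagent; the reagent reaches C13 from the face of H19, away from the pseudoaxial C20 methyl, so the γ-lactone stays cis-fused and the ethynyl carbon C7 ends up trans to C18 with C12 cis to C18, as in the target.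

Step 7
Reactants: 10 methyl (2S)-3-hydroxy-2-methylpropanoate
Product: 11 methyl (2S)-3-(benzyloxy)-2-methylpropanoate
Conditions: benzyl 2,2,2-trichloroacetimidate (1.3 equiv), TfOH (5 mol%), CH2Cl2/cyclohexane, 0 °C → rt
Reagents that add atoms: benzyl 2,2,2-trichloroacetimidate ClC(Cl)(Cl)C(=N)OCc1ccccc1
Why: Acid-catalysed O-benzylation with a trichloroacetimidate avoids the base that would racemise or eliminate the β-hydroxy ester, so the stereocentre is untouched.

Step 8
Reactants: 11 methyl (2S)-3-(benzyloxy)-2-methylpropanoate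
Product: 12 (2S)-3-(benzyloxy)-2-methylpropanal
Conditions: iBu2AlH (1.1 equiv), CH2Cl2, −78 °C; aq. KNaC4H4O6 (potassium sodium tartrate); used crude
Reagents that add atoms: none
Why: Partial ester reduction, since the tetrahedral aluminium hemiacetal is stable at −78 °C and releases the aldehyde only on work-up; the α-stereocentre survives because the aldehyde is used at once.

Step 9
Reactants: 12 (2S)-3-(benzyloxy)-2-methylpropanal
Product: 13 {[(2R,3E)-4-iodo-2-methylbut-3-en-1-yl]oxy}methylbenzene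
Conditions: CrCl2 (6 equiv), CHI3 (2 equiv), THF/1,4-dioxane, 0 °C → rt
Reagents that add atoms: iodoform IC(I)I
Why: Takai olefination, in which the geminal dichromium species from CHI3 adds to the aldehyde and eliminates to the (E)-vinyl iodide under non-basic conditions that do not epimerise C2 (the descriptor changes from S to R only because the priorities change).

Step 10
Reactants: 9 (3aR,7aS)-7a-ethynyl-4,4-dimethyl-3,3a,4,7a-tetrahydro-2-benzofuran-1,7-dione; 13 {[(2R,3E)-4-iodo-2-methylbut-3-en-1-yl]oxy}methylbenzene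
Product: 14 (3aR,7aS)-7a-[(3E,5R)-6-(benzyloxy)-5-methylhex-3-en-1-yn-1-yl]-4,4-dimethyl-3,3a,4,7a-tetrahydro-2-benzofuran-1,7-dione
Conditions: Pd(PPh3)2Cl2 (5 mol%), CuI (10 mol%), Et3N (3 equiv), THF, rt
Reagents that add atoms: none
Why: Sonogashira coupling of a terminal alkyne with an (E)-vinyl iodide runs at room temperature with retention of alkene geometry, and C13 carries no hydrogen so nothing can epimerise.

Step 11
Reactants: 14 (3aR,7aS)-7a-[(3E,5R)-6-(benzyloxy)-5-methylhex-3-en-1-yn-1-yl]-4,4-dimethyl-3,3a,4,7a-tetrahydro-2-benzofuran-1,7-dione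
Product: 15 (3aR,7aR)-7a-[(1Z,3E,5R)-6-(benzyloxy)-5-methylhexa-1,3-dien-1-yl]-4,4-dimethyl-3,3a,4,7a-tetrahydro-2-benzofuran-1,7-dione
Conditions: H2 (1 atm), Pd/CaCO3 poisoned with Pb(OAc)2 (Lindlar catalyst), quinoline, EtOAc, rt, stopped at 1 equiv H2
Reagents that add atoms: none
Why: Lindlar semi-hydrogenation adds H2 syn to the alkyne only and so gives the (Z)-alkene at C7=C6, leaving the (E)-alkene, the enone and the benzyl ether (7a becomes R by priority change only).

Step 12
Reactants: 15 (3aR,7aR)-7a-[(1Z,3E,5R)-6-(benzyloxy)-5-methylhexa-1,3-dien-1-yl]-4,4-dimethyl-3,3a,4,7a-tetrahydro-2-benzofuran-1,7-dione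
Product: 16 (5R,6S)-6-[(1Z,3E,5R)-6-(benzyloxy)-5-methylhexa-1,3-dien-1-yl]-5,6-bis(hydroxymethyl)-4,4-dimethylcyclohex-2-en-1-ol (both C1 epimers)
Conditions: LiAlH4 (3 equiv), THF, −40 °C → 0 °C; aq. KNaC4H4O6
Reagents that add atoms: none
Why: Hydride reduction opens the lactone to the C12 and C18 primary alcohols and reduces the enone carbonyl 1,2 (β-carbon shielded by the gem-dimethyl group); the new C14 carbinol centre is a mixture that the next step erases.

Step 13
Reactants: 16 (5R,6S)-6-[(1Z,3E,5R)-6-(benzyloxy)-5-methylhexa-1,3-dien-1-yl]-5,6-bis(hydroxymethyl)-4,4-dimethylcyclohex-2-en-1-ol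
Product: 18 (1R,2S,5R)-2-[(1Z,3E,5R)-6-(benzyloxy)-5-methylhexa-1,3-dien-1-yl]-2-(hydroxymethyl)-8,8-dimethyl-6-oxabicyclo[3.2.1]octan-3-one, via hydroxy enone 17 (not isolated)
Conditions: MnO2 (20 equiv), CH2Cl2, rt; filter; DBU (0.1 equiv), CH2Cl2, 0 °C → rt
Reagents that add atoms: none
Why: MnO2 oxidises only the allylic C14 alcohol, and the regenerated enone is then attacked at C16 by the C18 hydroxyl in a 5-exo-trig oxa-Michael addition whose bridge geometry fixes C16 as R, whereas attack by the C12 hydroxyl would need a boat-shaped 2-oxabicyclo[2.2.2]octane and should not compete.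

Step 14
Reactants: 18 (1R,2S,5R)-2-[(1Z,3E,5R)-6-(benzyloxy)-5-methylhexa-1,3-dien-1-yl]-2-(hydroxymethyl)-8,8-dimethyl-6-oxabicyclo[3.2.1]octan-3-one
Product: 19 [(1R,2S,5R)-2-[(1Z,3E,5R)-6-(benzyloxy)-5-methylhexa-1,3-dien-1-yl]-8,8-dimethyl-3-oxo-6-oxabicyclo[3.2.1]octan-2-yl]methyl prop-2-enoate
Conditions: acryloyl chloride (1.5 equiv), iPr2NEt (2 equiv), DMAP (5 mol%), CH2Cl2, −78 °C → 0 °C
Reagents that add atoms: acryloyl chloride C=CC(=O)Cl
Why: Nucleophilic acyl substitution at the only free hydroxyl, and because C13 has no hydrogen the β-acyloxy ketone cannot eliminate.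

Step 15
Reactants: 19 [(1R,2S,5R)-2-[(1Z,3E,5R)-6-(benzyloxy)-5-methylhexa-1,3-dien-1-yl]-8,8-dimethyl-3-oxo-6-oxabicyclo[3.2.1]octan-2-yl]methyl prop-2-enoate
Product: 20 (1R,2S,4a'R,5R,7'S,8a'S)-7'-[(2R)-1-(benzyloxy)propan-2-yl]-8,8-dimethyl-4a',7',8',8a'-tetrahydro-6-oxaspiro[bicyclo[3.2.1]octane-2,4'-isochromane]-1',3-dione (labels 2R,4S,7R,8S,13S,16R,19R; C5=C6 alkene)
Conditions: toluene (0.01 M), BHT (10 mol%), sealed tube, 170 °C
Reagents that add atoms: none
Why: Ester-tethered intramolecular Diels–Alder reaction helped by the quaternary C13 in the tether, in which the tether on the (Z) end of the diene allows only the cis-fused lactone (H7 and H8 cis), the (E) substituent at C4 ends up trans to C13, no 1,5-hydrogen shift is possible because the (Z) substituent is quaternary, and allylic 1,3-strain turns the bulky C19 arm of the spiro centre outward and the flat C14 carbonyl inward so that the acrylate should add to the diene face giving 7R, 8S and the C4 arrangement of the target.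

Step 16
Reactants: 20 (1R,2S,4a'R,5R,7'S,8a'S)-7'-[(2R)-1-(benzyloxy)propan-2-yl]-8,8-dimethyl-4a',7',8',8a'-tetrahydro-6-oxaspiro[bicyclo[3.2.1]octane-2,4'-isochromane]-1',3-dione
Product: 21 (1R,2S,4a'R,5R,7'R,8a'S)-7'-[(2R)-1-hydroxypropan-2-yl]-8,8-dimethyl-4a',5',6',7',8',8a'-hexahydro-6-oxaspiro[bicyclo[3.2.1]octane-2,4'-isochromane]-1',3-dione
Conditions: H2 (1 atm), Pd/C (10 wt%), EtOAc/EtOH, rt
Reagents that add atoms: none
Why: Catalytic hydrogenation saturates the cis-disubstituted C5=C6 alkene without creating a stereocentre and hydrogenolysis removes the benzyl ether in the same operation, while ketone, lactone and ether bridge are inert.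

Step 17
Reactants: 21 (1R,2S,4a'R,5R,7'R,8a'S)-7'-[(2R)-1-hydroxypropan-2-yl]-8,8-dimethyl-4a',5',6',7',8',8a'-hexahydro-6-oxaspiro[bicyclo[3.2.1]octane-2,4'-isochromane]-1',3-dione
Product: 22 (2R)-2-[(1R,2S,4a'R,5R,7'R,8a'S)-8,8-dimethyl-1',3-dioxo-4a',5',6',7',8',8a'-hexahydro-6-oxaspiro[bicyclo[3.2.1]octane-2,4'-isochroman]-7'-yl]propanoic acid (target)
Conditions: TEMPO (0.2 equiv), PhI(OAc)2 (2.5 equiv), MeCN/H2O (1:1), rt
Reagents that add atoms: water O
Why: Oxoammonium (TEMPO) oxidation takes the primary alcohol to the aldehyde and its hydrate on to the acid under near-neutral conditions that do not epimerise C2 or C8 or open the β-alkoxy ketone.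

**Compound list**

1 | 4,4-dimethylcyclohex-2-en-1-one | CC1(C)CCC(=O)C=C1 | starting material
2 | 4,4-dimethylcyclohexa-2,5-dien-1-one | CC1(C)C=CC(=O)C=C1 | intermediate
3 | chloromethyl propan-2-yl carbonate | CC(C)OC(=O)OCCl | starting material
4 | iodomethyl propan-2-yl carbonate | CC(C)OC(=O)OCI | intermediate
5 | iodo{[(propan-2-yloxy)carbonyloxy]methyl}zinc (organozinc iodide, not isolated) | CC(C)OC(=O)OC[Zn]I | intermediate
6 | {[(propan-2-yloxy)carbonyloxy]methyl}[(trimethylsilyl)methyl]zinc | CC(C)OC(=O)OC[Zn]C[Si](C)(C)C | intermediate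
7 | [(1S)-2,2-dimethyl-5-oxocyclohex-3-en-1-yl]methyl propan-2-yl carbonate (label 19S) | O=C1C=CC(C)(C)[C@@H](COC(=O)OC(C)C)C1 | intermediate
8 | (3aS,7aR)-4,4-dimethyl-3,3a,4,7a-tetrahydro-2-benzofuran-1,7-dione (cis-fused β-keto γ-lactone) | O=C1OC[C@@H]2C(C)(C)C=CC(=O)[C@H]12 | intermediate
9 | (3aR,7aS)-7a-ethynyl-4,4-dimethyl-3,3a,4,7a-tetrahydro-2-benzofuran-1,7-dione | O=C1OC[C@@H]2C(C)(C)C=CC(=O)[C@]12C#C | intermediate
10 | methyl (2S)-3-hydroxy-2-methylpropanoate | C[C@@H](CO)C(=O)OC | starting material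
11 | methyl (2S)-3-(benzyloxy)-2-methylpropanoate | C[C@@H](COCc1ccccc1)C(=O)OC | intermediate
12 | (2S)-3-(benzyloxy)-2-methylpropanal | C[C@@H](COCc1ccccc1)C=O | intermediate
13 | {[(2R,3E)-4-iodo-2-methylbut-3-en-1-yl]oxy}methylbenzene | C[C@@H](COCc1ccccc1)/C=C/I | intermediate
14 | (3aR,7aS)-7a-[(3E,5R)-6-(benzyloxy)-5-methylhex-3-en-1-yn-1-yl]-4,4-dimethyl-3,3a,4,7a-tetrahydro-2-benzofuran-1,7-dione | O=C1OC[C@@H]2C(C)(C)C=CC(=O)[C@]12C#C/C=C/[C@@H](C)COCc1ccccc1 | intermediate
15 | (3aR,7aR)-7a-[(1Z,3E,5R)-6-(benzyloxy)-5-methylhexa-1,3-dien-1-yl]-4,4-dimethyl-3,3a,4,7a-tetrahydro-2-benzofuran-1,7-dione | O=C1OC[C@@H]2C(C)(C)C=CC(=O)[C@]12/C=C\C=C\[C@@H](C)COCc1ccccc1 | intermediate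
16 | (5R,6S)-6-[(1Z,3E,5R)-6-(benzyloxy)-5-methylhexa-1,3-dien-1-yl]-5,6-bis(hydroxymethyl)-4,4-dimethylcyclohex-2-en-1-ol (both C1 epimers) | OC[C@@H]1C(C)(C)C=CC(O)[C@@]1(CO)/C=C\C=C\[C@@H](C)COCc1ccccc1 | intermediate
17 | (5R,6S)-6-[(1Z,3E,5R)-6-(benzyloxy)-5-methylhexa-1,3-dien-1-yl]-5,6-bis(hydroxymethyl)-4,4-dimethylcyclohex-2-en-1-one (hydroxy enone, not isolated) | OC[C@@H]1C(C)(C)C=CC(=O)[C@@]1(CO)/C=C\C=C\[C@@H](C)COCc1ccccc1 | intermediate
18 | (1R,2S,5R)-2-[(1Z,3E,5R)-6-(benzyloxy)-5-methylhexa-1,3-dien-1-yl]-2-(hydroxymethyl)-8,8-dimethyl-6-oxabicyclo[3.2.1]octan-3-one | OC[C@@]1(/C=C\C=C\[C@@H](C)COCc2ccccc2)C(=O)C[C@H]2OC[C@@H]1C2(C)C | intermediate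
19 | [(1R,2S,5R)-2-[(1Z,3E,5R)-6-(benzyloxy)-5-methylhexa-1,3-dien-1-yl]-8,8-dimethyl-3-oxo-6-oxabicyclo[3.2.1]octan-2-yl]methyl prop-2-enoate | C=CC(=O)OC[C@@]1(/C=C\C=C\[C@@H](C)COCc2ccccc2)C(=O)C[C@H]2OC[C@@H]1C2(C)C | intermediate
20 | (1R,2S,4a'R,5R,7'S,8a'S)-7'-[(2R)-1-(benzyloxy)propan-2-yl]-8,8-dimethyl-4a',7',8',8a'-tetrahydro-6-oxaspiro[bicyclo[3.2.1]octane-2,4'-isochromane]-1',3-dione (labels 2R,4S,7R,8S,13S,16R,19R) | C[C@@H](COCc3ccccc3)[C@@H]1C=C[C@@H]2[C@H](C1)C(=O)OC[C@]21C(=O)C[C@H]2OC[C@@H]1C2(C)C | intermediate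
21 | (1R,2S,4a'R,5R,7'R,8a'S)-7'-[(2R)-1-hydroxypropan-2-yl]-8,8-dimethyl-4a',5',6',7',8',8a'-hexahydro-6-oxaspiro[bicyclo[3.2.1]octane-2,4'-isochromane]-1',3-dione | C[C@@H](CO)[C@@H]1CC[C@@H]2[C@H](C1)C(=O)OC[C@]21C(=O)C[C@H]2OC[C@@H]1C2(C)C | intermediate
22 | (2R)-2-[(1R,2S,4a'R,5R,7'R,8a'S)-8,8-dimethyl-1',3-dioxo-4a',5',6',7',8',8a'-hexahydro-6-oxaspiro[bicyclo[3.2.1]octane-2,4'-isochroman]-7'-yl]propanoic acid (labels 2R,4R,7R,8S,13S,16R,19R) | C[C@@H](C(=O)O)[C@@H]1CC[C@@H]2[C@H](C1)C(=O)OC[C@]21C(=O)C[C@H]2OC[C@@H]1C2(C)C | target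

**Step count**

Total: 17 steps. Longest linear sequence: 13 steps (3 → 4 → 6 → 7 → 8 → 9 → 14 → 15 → 16 → 18 → 19 → 20 → 21 → 22); 12 steps counted from 1.

**The three steps most likely to fail**

Step 4 (new combination of an α-oxygenated mixed diorganozinc with the chiral copper catalyst; reactivity, group-transfer selectivity and enantioselectivity are unproven). The fallback sets out from 2 and comes back at 7. A rhodium-catalysed asymmetric 1,4-addition of CH2=CHBF3K ([RhCl(cod)]2, BINAP antipode chosen as above, dioxane/H2O, 80 °C) desymmetrises 2 to (5R)-5-ethenyl-4,4-dimethylcyclohex-2-en-1-one F1. Ozone (CH2Cl2/MeOH, −78 °C, Sudan red end point, then Me2S) cleaves only the electron-rich vinyl group to (1S)-2,2-dimethyl-5-oxocyclohex-3-ene-1-carbaldehyde F2. This is reduced at once with NaBH(OAc)3 to (5S)-5-(hydroxymethyl)-4,4-dimethylcyclohex-2-en-1-one F3, and isopropyl chloroformate/pyridine traps the open-chain alcohol as 7.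

Step 13 (the C12 hydroxyl may compete in the oxa-Michael addition, or the β-hydroxy ketone may lose formaldehyde under base). The fallback sets out from 15 and comes back at 19; it closes the ether bridge before the second primary alcohol exists. Catalytic NaOMe in MeOH at 0 °C opens the activated lactone, and the freed C18 alkoxide adds to the enone to give methyl (1R,2R,5R)-2-[(1Z,3E,5R)-6-(benzyloxy)-5-methylhexa-1,3-dien-1-yl]-8,8-dimethyl-3-oxo-6-oxabicyclo[3.2.1]octane-2-carboxylate F4. LiAlH4 reduces ester and ketone to (1R,2S,5R)-2-[(1Z,3E,5R)-6-(benzyloxy)-5-methylhexa-1,3-dien-1-yl]-2-(hydroxymethyl)-8,8-dimethyl-6-oxabicyclo[3.2.1]octan-3-ol F5 (both C3 epimers). Acryloyl chloride/iPr2NEt at −78 °C acylates only the primary hydroxyl to [(1R,2S,5R)-2-[(1Z,3E,5R)-6-(benzyloxy)-5-methylhexa-1,3-dien-1-yl]-3-hydroxy-8,8-dimethyl-6-oxabicyclo[3.2.1]octan-2-yl]methyl prop-2-enoate F6, and Dess–Martin periodinane oxidises the hindered secondary alcohol to 19.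

Step 15 (the ester tether and the (Z)-diene both slow the cycloaddition, and the facial selectivity rests on a conformational argument). The fallback sets out from 18 and comes back at 20; it uses a more reactive dienophile with a traceless activating group. 2-Bromoacrylic acid/DCC/DMAP gives [(1R,2S,5R)-2-[(1Z,3E,5R)-6-(benzyloxy)-5-methylhexa-1,3-dien-1-yl]-8,8-dimethyl-3-oxo-6-oxabicyclo[3.2.1]octan-2-yl]methyl 2-bromoprop-2-enoate F7. This should cyclise at or below 110 °C, under the same geometric constraints, to (1R,2R,4a'S,5R,7'S,8a'R)-7'-[(2R)-1-(benzyloxy)propan-2-yl]-8a'-bromo-8,8-dimethyl-4a',7',8',8a'-tetrahydro-6-oxaspiro[bicyclo[3.2.1]octane-2,4'-isochromane]-1',3-dione F8. Bu3SnH/AIBN (toluene, 80 °C) then replaces bromine by hydrogen from the convex face to give 20. If some C8 epimer forms, brief DBU equilibration should favour the cis-fused lactone, in which H7 rather than a ring carbon sits between the two arms of the spiro ring.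

**Further compounds**

F1 | step 4 | (5R)-5-ethenyl-4,4-dimethylcyclohex-2-en-1-one | O=C1C=CC(C)(C)[C@@H](C=C)C1
F2 | step 4 | (1S)-2,2-dimethyl-5-oxocyclohex-3-ene-1-carbaldehyde | O=C1C=CC(C)(C)[C@@H](C=O)C1
F3 | step 4 | (5S)-5-(hydroxymethyl)-4,4-dimethylcyclohex-2-en-1-one | O=C1C=CC(C)(C)[C@@H](CO)C1
F4 | step 13 | methyl (1R,2R,5R)-2-[(1Z,3E,5R)-6-(benzyloxy)-5-methylhexa-1,3-dien-1-yl]-8,8-dimethyl-3-oxo-6-oxabicyclo[3.2.1]octane-2-carboxylate | COC(=O)[C@@]1(/C=C\C=C\[C@@H](C)COCc2ccccc2)C(=O)C[C@H]2OC[C@@H]1C2(C)C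
F5 | step 13 | (1R,2S,5R)-2-[(1Z,3E,5R)-6-(benzyloxy)-5-methylhexa-1,3-dien-1-yl]-2-(hydroxymethyl)-8,8-dimethyl-6-oxabicyclo[3.2.1]octan-3-ol (both C3 epimers) | OC[C@@]1(/C=C\C=C\[C@@H](C)COCc2ccccc2)C(O)C[C@H]2OC[C@@H]1C2(C)C
F6 | step 13 | [(1R,2S,5R)-2-[(1Z,3E,5R)-6-(benzyloxy)-5-methylhexa-1,3-dien-1-yl]-3-hydroxy-8,8-dimethyl-6-oxabicyclo[3.2.1]octan-2-yl]methyl prop-2-enoate (both C3 epimers) | C=CC(=O)OC[C@@]1(/C=C\C=C\[C@@H](C)COCc2ccccc2)C(O)C[C@H]2OC[C@@H]1C2(C)C
F7 | step 15 | [(1R,2S,5R)-2-[(1Z,3E,5R)-6-(benzyloxy)-5-methylhexa-1,3-dien-1-yl]-8,8-dimethyl-3-oxo-6-oxabicyclo[3.2.1]octan-2-yl]methyl 2-bromoprop-2-enoate | C=C(Br)C(=O)OC[C@@]1(/C=C\C=C\[C@@H](C)COCc2ccccc2)C(=O)C[C@H]2OC[C@@H]1C2(C)C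
F8 | step 15 | (1R,2R,4a'S,5R,7'S,8a'R)-7'-[(2R)-1-(benzyloxy)propan-2-yl]-8a'-bromo-8,8-dimethyl-4a',7',8',8a'-tetrahydro-6-oxaspiro[bicyclo[3.2.1]octane-2,4'-isochromane]-1',3-dione | C[C@@H](COCc3ccccc3)[C@@H]1C=C[C@@H]2[C@](Br)(C1)C(=O)OC[C@]21C(=O)C[C@H]2OC[C@@H]1C2(C)C
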